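## Retrosynthetic overview

1. Leachianone A (30) ⇐ its 5-O-methyl ether 29 (chelation-controlled demethylation) ⇐ chalcone 28. Ring C is the only ring built and is closed last, by an enantioselective 6-endo oxa-Michael addition that sets C2 (S); the 6'-OMe blocks closure through the other ortho oxygen.
2. 28 ⇐ Claisen–Schmidt union of the ring A ketone 21 and the ring B aldehyde 25 (rings A and B both come from resorcinol).
3. 21 ⇐ arene 18, whose lavandulyl chain is assembled on ring A by boron-to-carbon 1,2-shifts. Key step: benzyl boronate 8 + lithiated carbamate 11 → 13, a stereospecific, ionic 1,2-shift of the benzylic carbon that forms C1''–C2'' and sets C2'' (R); Zweifel olefination then adds the isopropenyl group.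
4. 8 ⇐ 1-methoxy-3,5-bis(methoxymethoxy)benzene 5 ⇐ resorcinol by meta C–H borylation/oxidation; the side-chain carbons come from 4-methylpent-3-en-1-ol and 2-bromopropene.
5. 25 ⇐ resorcinol by Vilsmeier–Haack formylation and two selective O-alkylations.

The enantiomer of the acid that gives 2S is used in step 13; the dr of the first run shows the sense (the C2 epimers are diastereomers).

(C1'' = benzylic CH2 of the lavandulyl group, C2'' = its stereocentre.)

## Route

Step 1
Reactants: 1 resorcinol (benzene-1,3-diol)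
Product: 2 1,3-bis(methoxymethoxy)benzene
Conditions: NaH, MOMCl, DMF, 0 °C → rt
Reagents that add atoms: chloromethyl methyl ether (MOMCl), COCCl
Why: Double Williamson O-alkylation of the bis-phenoxide gives the bis-MOM ether, which protects both phenols and later serves as the directing group for ring lithiation.

Step 2
Reactants: 2 1,3-bis(methoxymethoxy)benzene
Product: 4 3,5-bis(methoxymethoxy)phenol, via aryl boronic ester 3 (not isolated)
Conditions: B2pin2, [Ir(OCH3)(C8H12)]2 (1.5 mol%), 4,4'-di-tert-butyl-2,2'-bipyridine (3 mol%), THF, 80 °C; then NaOH (aq), H2O2 (30%), 0 °C → rt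
Reagents that add atoms: hydrogen peroxide, OO
Why: Iridium-catalysed C–H borylation is sterically controlled and takes the only C–H without an ortho substituent (C5), and the boronate is oxidised in the same pot (1,2-shift of the aryl group from boron to oxygen) to the phenol.

Step 3
Reactants: 4 3,5-bis(methoxymethoxy)phenol
Product: 5 1-methoxy-3,5-bis(methoxymethoxy)benzene
Conditions: MeI, K2CO3, acetone, 56 °C
Reagents that add atoms: iodomethane, CI
Why: Williamson methylation of the single free phenol marks the future O5 with a group that survives the MOM removal, so that later only O1 can close ring C.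

Step 4
Reactants: 5 1-methoxy-3,5-bis(methoxymethoxy)benzene
Product: 8 2-{[4-methoxy-2,6-bis(methoxymethoxy)phenyl]methyl}-4,4,5,5-tetramethyl-1,3,2-dioxaborolane, via aryllithium 6 (not isolated), via chloromethyl borate complex 7 (not isolated)
Conditions: n-BuLi, THF, 0 °C, 1 h; ClCH2Bpin, −78 °C → rt, 16 h
Reagents that add atoms: 2-(chloromethyl)-4,4,5,5-tetramethyl-1,3,2-dioxaborolane, ClCB1OC(C)(C)C(C)(C)O1
Why: Directed ortho-metalation takes the C–H flanked by the two MOM ethers (stronger directors than OMe), and the borate formed with the chloromethyl boronate undergoes a Matteson-type 1,2-shift of the aryl group from boron to carbon with loss of chloride to give the benzylic boronate.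

Step 5
Reactants: 9 4-methylpent-3-en-1-ol
Product: 10 4-methylpent-3-en-1-yl N,N-diisopropylcarbamate
Conditions: NaH, i-Pr2NCOCl, THF, 66 °C
Reagents that add atoms: N,N-diisopropylcarbamoyl chloride, CC(C)N(C(C)C)C(=O)Cl
Why: Carbamoylation of the primary alkoxide gives the Hoppe carbamate, whose carbonyl directs the enantioselective α-lithiation and which is the leaving group of the next step.

Step 6
Reactants: 10 4-methylpent-3-en-1-yl N,N-diisopropylcarbamate; 8 2-{[4-methoxy-2,6-bis(methoxymethoxy)phenyl]methyl}-4,4,5,5-tetramethyl-1,3,2-dioxaborolane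
Product: 13 2-{(2R)-1-[4-methoxy-2,6-bis(methoxymethoxy)phenyl]-5-methylhex-4-en-2-yl}-4,4,5,5-tetramethyl-1,3,2-dioxaborolane, via lithiated carbamate 11 (not isolated), via borate complex 12 (not isolated)
Conditions: 10, s-BuLi, (−)-sparteine, Et2O, −78 °C, 5 h; then 8, −78 °C, 1 h; then 35 °C, 12 h
Reagents that add atoms: none
Why: Hoppe–Aggarwal lithiation–borylation: (−)-sparteine·s-BuLi removes the pro-S proton of 10 to give configurationally stable (S)-11, which adds to the boron of 8 with retention, and on warming the benzylic carbon shifts 1,2 from boron to carbon antiperiplanar to the carbamate (ionic 1,2-metallate shift, inversion at carbon), which forms the C1''–C2'' bond and sets C2'' as R (er about 97:3 expected).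

Step 7
Reactants: 13 2-{(2R)-1-[4-methoxy-2,6-bis(methoxymethoxy)phenyl]-5-methylhex-4-en-2-yl}-4,4,5,5-tetramethyl-1,3,2-dioxaborolane; 14 2-bromopropene
Product: 18 5-methoxy-1,3-bis(methoxymethoxy)-2-[(2R)-5-methyl-2-(prop-1-en-2-yl)hex-4-en-1-yl]benzene, via isopropenyllithium 15 (not isolated), via alkenyl borate complex 16 (not isolated), via iodo boronic ester 17 (not isolated)
Conditions: 14, t-BuLi, THF, −78 °C; then 13, −78 → 0 °C; I2 (1.5 equiv), MeOH, −78 °C; NaOMe, MeOH, −78 °C → rt; Na2S2O3 (aq)
Reagents that add atoms: none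
Why: Zweifel olefination: iodine activates the alkenyl group of the borate, the secondary alkyl group shifts 1,2 from boron to carbon with retention at the stereocentre, and methoxide-induced anti elimination of boron and iodide gives the isopropenyl group, the small excess of I2 at −78 °C sparing the electron-rich arene and the trisubstituted alkene.

Step 8
Reactants: 18 5-methoxy-1,3-bis(methoxymethoxy)-2-[(2R)-5-methyl-2-(prop-1-en-2-yl)hex-4-en-1-yl]benzene; 19 N-methoxy-N-methylacetamide
Product: 21 1-{6-methoxy-2,4-bis(methoxymethoxy)-3-[(2R)-5-methyl-2-(prop-1-en-2-yl)hex-4-en-1-yl]phenyl}ethan-1-one, via aryllithium 20 (not isolated)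
Conditions: n-BuLi, THF, 0 °C, 1 h; then 19, −78 → 0 °C; NH4Cl (aq)
Reagents that add atoms: none
Why: Directed ortho-metalation at one of the two equivalent C–H positions between OMe and OMOM followed by Weinreb ketone synthesis (stable tetrahedral adduct, no over-addition) places the acetyl group next to the MOM-protected O1, and the lavandulyl centre is not deprotonated under these conditions.

Step 9
Reactants: 1 resorcinol (benzene-1,3-diol)
Product: 23 2,4-dihydroxybenzaldehyde, via iminium chloride 22 (not isolated)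
Conditions: POCl3, DMF, MeCN, −15 °C → rt; then H2O, 50 °C
Reagents that add atoms: N,N-dimethylformamide, CN(C)C=O (formyl carbon); water, O (aldehyde oxygen)
Why: Vilsmeier–Haack formylation attacks resorcinol at C4 (para to one OH, ortho to the other), and hydrolysis of the iminium salt gives the aldehyde.

Step 10
Reactants: 23 2,4-dihydroxybenzaldehyde
Product: 25 2-methoxy-4-(methoxymethoxy)benzaldehyde, via mono-MOM aldehyde 24 (not isolated)
Conditions: MOMCl (1.05 equiv), K2CO3, acetone, 0 °C → rt; then MeI, K2CO3, 56 °C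
Reagents that add atoms: chloromethyl methyl ether (MOMCl), COCCl; iodomethane, CI
Why: Selective Williamson alkylation: the 4-OH is the more acidic and is not hydrogen-bonded to the aldehyde, so one equivalent of MOMCl takes it at room temperature, and the chelated 2-OH is then methylated at reflux in the same pot.

Step 11
Reactants: 21 1-{6-methoxy-2,4-bis(methoxymethoxy)-3-[(2R)-5-methyl-2-(prop-1-en-2-yl)hex-4-en-1-yl]phenyl}ethan-1-one; 25 2-methoxy-4-(methoxymethoxy)benzaldehyde
Product: 27 (E)-3-[2-methoxy-4-(methoxymethoxy)phenyl]-1-{6-methoxy-2,4-bis(methoxymethoxy)-3-[(2R)-5-methyl-2-(prop-1-en-2-yl)hex-4-en-1-yl]phenyl}prop-2-en-1-one, via aldol adduct 26 (not isolated)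
Conditions: KOH, EtOH/H2O, rt, 36 h
Reagents that add atoms: none
Why: Claisen–Schmidt condensation: the methyl ketone enolate adds to the non-enolisable aldehyde and E1cB dehydration gives the E-chalcone, while the MOM ethers, the alkenes and the non-acidic lavandulyl centre are stable to KOH.

Step 12
Reactants: 27 (E)-3-[2-methoxy-4-(methoxymethoxy)phenyl]-1-{6-methoxy-2,4-bis(methoxymethoxy)-3-[(2R)-5-methyl-2-(prop-1-en-2-yl)hex-4-en-1-yl]phenyl}prop-2-en-1-one
Product: 28 (E)-1-{2,4-dihydroxy-6-methoxy-3-[(2R)-5-methyl-2-(prop-1-en-2-yl)hex-4-en-1-yl]phenyl}-3-(4-hydroxy-2-methoxyphenyl)prop-2-en-1-one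
Conditions: HCl (3 M aq), MeOH, 25 °C
Reagents that add atoms: none
Why: Acid-catalysed acetal methanolysis removes all three MOM groups while C2 does not yet exist, so no C2 configuration can be lost to acid; dilute acid at 25 °C is the usual practice for prenylated 2'-hydroxychalcones, the methyl ethers stay, and any flavanone formed by background closure is removed by chromatography.

Step 13
Reactants: 28 (E)-1-{2,4-dihydroxy-6-methoxy-3-[(2R)-5-methyl-2-(prop-1-en-2-yl)hex-4-en-1-yl]phenyl}-3-(4-hydroxy-2-methoxyphenyl)prop-2-en-1-one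
Product: 29 (2S)-7-hydroxy-2-(4-hydroxy-2-methoxyphenyl)-5-methoxy-8-[(2R)-5-methyl-2-(prop-1-en-2-yl)hex-4-en-1-yl]-2,3-dihydro-4H-chromen-4-one
Conditions: 3,3'-bis(2,4,6-triisopropylphenyl)-1,1'-binaphthyl-2,2'-diyl hydrogen phosphate, C50H57O4P (10 mol%, whichever enantiomer gives 29), toluene/CH2Cl2 (2:1), 4 Å molecular sieves, 30 °C, stopped at full conversion
Reagents that add atoms: none
Why: Proposed new method: a chiral phosphoric acid is used for the enantioselective 6-endo oxa-Michael closure of an unactivated 2'-hydroxychalcone; the acid hydrogen-bonds the enone carbonyl while its P=O accepts the 2'-OH proton, the 4-hydroxy-2-methoxyphenyl group gives the bound enone vinylogous para-quinone-methide character so that this weak acid (too weak to protonate the lavandulyl alkenes) suffices, the 6'-OMe leaves O2' as the only nucleophile, and the 2,4,6-triisopropylphenyl pocket controls which face of C-beta is attacked, so that ring C is formed and C2 is set as S under catalyst control irrespective of the remote R centre; the closest known reaction types are the phosphoric acid-catalysed aza-Michael cyclisation of 2'-aminochalcones and phosphoric acid-catalysed additions of O-nucleophiles to para-quinone methides.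

Step 14
Reactants: 29 (2S)-7-hydroxy-2-(4-hydroxy-2-methoxyphenyl)-5-methoxy-8-[(2R)-5-methyl-2-(prop-1-en-2-yl)hex-4-en-1-yl]-2,3-dihydro-4H-chromen-4-one
Product: 30 leachianone A, (2S)-5,7-dihydroxy-2-(4-hydroxy-2-methoxyphenyl)-8-[(2R)-5-methyl-2-(prop-1-en-2-yl)hex-4-en-1-yl]-2,3-dihydro-4H-chromen-4-one
Conditions: MgI2·O(C2H5)2, THF, 60 °C; then NH4Cl (aq)
Reagents that add atoms: none
Why: Chelation-assisted ether cleavage: magnesium binds the C4 carbonyl and the peri 5-OMe oxygen and iodide removes that methyl group by SN2 (a reaction known for 5-O-methyl-8-prenylflavanones), while the unchelated 2'-OMe, the alkenes and both stereocentres are left alone because no Brønsted acid or base is present and the pyranone ring stays closed.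

## Compound list

1 | resorcinol (benzene-1,3-diol) | Oc1cccc(O)c1 | starting material
2 | 1,3-bis(methoxymethoxy)benzene | COCOc1cccc(OCOC)c1 | intermediate
3 | 2-[3,5-bis(methoxymethoxy)phenyl]-4,4,5,5-tetramethyl-1,3,2-dioxaborolane | COCOc1cc(OCOC)cc(B2OC(C)(C)C(C)(C)O2)c1 | intermediate
4 | 3,5-bis(methoxymethoxy)phenol | COCOc1cc(O)cc(OCOC)c1 | intermediate
5 | 1-methoxy-3,5-bis(methoxymethoxy)benzene | COCOc1cc(OC)cc(OCOC)c1 | intermediate
6 | [4-methoxy-2,6-bis(methoxymethoxy)phenyl]lithium | [Li]c1c(OCOC)cc(OC)cc1OCOC | intermediate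
7 | lithium (chloromethyl)[4-methoxy-2,6-bis(methoxymethoxy)phenyl](pinacolato)borate | [Li+].ClC[B-]1(c2c(OCOC)cc(OC)cc2OCOC)OC(C)(C)C(C)(C)O1 | intermediate
8 | 2-{[4-methoxy-2,6-bis(methoxymethoxy)phenyl]methyl}-4,4,5,5-tetramethyl-1,3,2-dioxaborolane | COCOc1cc(OC)cc(OCOC)c1CB1OC(C)(C)C(C)(C)O1 | intermediate
9 | 4-methylpent-3-en-1-ol | CC(C)=CCCO | starting material
10 | 4-methylpent-3-en-1-yl N,N-diisopropylcarbamate | CC(C)=CCCOC(=O)N(C(C)C)C(C)C | intermediate
11 | (1S)-1-lithio-4-methylpent-3-en-1-yl N,N-diisopropylcarbamate (as its (−)-sparteine complex) | CC(C)=CC[C@H]([Li])OC(=O)N(C(C)C)C(C)C | intermediate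
12 | lithium {(1S)-1-[(diisopropylcarbamoyl)oxy]-4-methylpent-3-en-1-yl}{[4-methoxy-2,6-bis(methoxymethoxy)phenyl]methyl}(pinacolato)borate | [Li+].CC(C)=CC[C@H]([B-]1(Cc2c(OCOC)cc(OC)cc2OCOC)OC(C)(C)C(C)(C)O1)OC(=O)N(C(C)C)C(C)C | intermediate
13 | 2-{(2R)-1-[4-methoxy-2,6-bis(methoxymethoxy)phenyl]-5-methylhex-4-en-2-yl}-4,4,5,5-tetramethyl-1,3,2-dioxaborolane | CC(C)=CC[C@H](Cc1c(OCOC)cc(OC)cc1OCOC)B1OC(C)(C)C(C)(C)O1 | intermediate
14 | 2-bromopropene | C=C(C)Br | starting material
15 | prop-1-en-2-yllithium (isopropenyllithium) | [Li]C(C)=C | intermediate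
16 | lithium {(2R)-1-[4-methoxy-2,6-bis(methoxymethoxy)phenyl]-5-methylhex-4-en-2-yl}(prop-1-en-2-yl)(pinacolato)borate | [Li+].CC(C)=CC[C@H](Cc1c(OCOC)cc(OC)cc1OCOC)[B-]1(C(C)=C)OC(C)(C)C(C)(C)O1 | intermediate
17 | 2-{(3R)-1-iodo-3-{[4-methoxy-2,6-bis(methoxymethoxy)phenyl]methyl}-2,6-dimethylhept-5-en-2-yl}-4,4,5,5-tetramethyl-1,3,2-dioxaborolane (both C2 epimers) | CC(C)=CC[C@H](Cc1c(OCOC)cc(OC)cc1OCOC)C(C)(CI)B1OC(C)(C)C(C)(C)O1 | intermediate
18 | 5-methoxy-1,3-bis(methoxymethoxy)-2-[(2R)-5-methyl-2-(prop-1-en-2-yl)hex-4-en-1-yl]benzene | C=C(C)[C@H](CC=C(C)C)Cc1c(OCOC)cc(OC)cc1OCOC | intermediate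
19 | N-methoxy-N-methylacetamide | CON(C)C(C)=O | starting material
20 | {6-methoxy-2,4-bis(methoxymethoxy)-3-[(2R)-5-methyl-2-(prop-1-en-2-yl)hex-4-en-1-yl]phenyl}lithium | C=C(C)[C@H](CC=C(C)C)Cc1c(OCOC)cc(OC)c([Li])c1OCOC | intermediate
21 | 1-{6-methoxy-2,4-bis(methoxymethoxy)-3-[(2R)-5-methyl-2-(prop-1-en-2-yl)hex-4-en-1-yl]phenyl}ethan-1-one | C=C(C)[C@H](CC=C(C)C)Cc1c(OCOC)cc(OC)c(C(C)=O)c1OCOC | intermediate
22 | [(2,4-dihydroxyphenyl)methylidene]dimethylammonium chloride | C[N+](C)=Cc1ccc(O)cc1O.[Cl-] | intermediate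
23 | 2,4-dihydroxybenzaldehyde | O=Cc1ccc(O)cc1O | intermediate
24 | 2-hydroxy-4-(methoxymethoxy)benzaldehyde | COCOc1ccc(C=O)c(O)c1 | intermediate
25 | 2-methoxy-4-(methoxymethoxy)benzaldehyde | COCOc1ccc(C=O)c(OC)c1 | intermediate
26 | 3-hydroxy-3-[2-methoxy-4-(methoxymethoxy)phenyl]-1-{6-methoxy-2,4-bis(methoxymethoxy)-3-[(2R)-5-methyl-2-(prop-1-en-2-yl)hex-4-en-1-yl]phenyl}propan-1-one (both carbinol epimers) | C=C(C)[C@H](CC=C(C)C)Cc1c(OCOC)cc(OC)c(C(=O)CC(O)c2ccc(OCOC)cc2OC)c1OCOC | intermediate
27 | (E)-3-[2-methoxy-4-(methoxymethoxy)phenyl]-1-{6-methoxy-2,4-bis(methoxymethoxy)-3-[(2R)-5-methyl-2-(prop-1-en-2-yl)hex-4-en-1-yl]phenyl}prop-2-en-1-one | C=C(C)[C@H](CC=C(C)C)Cc1c(OCOC)cc(OC)c(C(=O)/C=C/c2ccc(OCOC)cc2OC)c1OCOC | intermediate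
28 | (E)-1-{2,4-dihydroxy-6-methoxy-3-[(2R)-5-methyl-2-(prop-1-en-2-yl)hex-4-en-1-yl]phenyl}-3-(4-hydroxy-2-methoxyphenyl)prop-2-en-1-one | C=C(C)[C@H](CC=C(C)C)Cc1c(O)cc(OC)c(C(=O)/C=C/c2ccc(O)cc2OC)c1O | intermediate
29 | (2S)-7-hydroxy-2-(4-hydroxy-2-methoxyphenyl)-5-methoxy-8-[(2R)-5-methyl-2-(prop-1-en-2-yl)hex-4-en-1-yl]-2,3-dihydro-4H-chromen-4-one | C=C(C)[C@H](CC=C(C)C)Cc1c(O)cc(OC)c2c1O[C@H](c1ccc(O)cc1OC)CC2=O | intermediate
30 | leachianone A, (2S)-5,7-dihydroxy-2-(4-hydroxy-2-methoxyphenyl)-8-[(2R)-5-methyl-2-(prop-1-en-2-yl)hex-4-en-1-yl]-2,3-dihydro-4H-chromen-4-one | C=C(C)[C@H](CC=C(C)C)Cc1c(O)cc(O)c2c1O[C@H](c1ccc(O)cc1OC)CC2=O | target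

## Step count and risk

Total step count: 14. Longest linear sequence: 11 steps (1, 2, 3, 4, 6, 7, 8, 11, 12, 13, 14).

Steps most likely to fail:

Step 13 (the proposed new cyclisation). The rate and the selectivity of a phosphoric acid-catalysed closure of an unactivated 2'-hydroxychalcone are not known. The fallback uses known chemistry and replaces asymmetric catalysis by resolution with recycling. It sets out from 28: NaOAc in EtOH at reflux closes ring C by the ordinary base-mediated oxa-Michael addition and gives 29 together with its C2 epimer, the (2R,2''R) flavanone F2, in about equal amounts. The two are diastereomers and are separated by preparative HPLC on an amylose tris(3,5-dimethylphenylcarbamate) phase. F2 is returned to the same NaOAc conditions, which re-equilibrate C2 through ring opening to 28. The fallback comes back to the route at 29.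

Step 6 (lithiation–borylation). The hindered benzyl boronate 8, which carries four ether oxygens, may form the borate slowly, or the 1,2-shift may stall, and the step needs stoichiometric (−)-sparteine. The fallback sets out from 8 and replaces the stoichiometric chiral carbenoid by a catalytic enantioselective conjunctive cross-coupling. Vinyllithium (from Sn(CH=CH2)4 and n-BuLi) adds to 8 to give the lithium vinyl borate complex F1. Pd(OAc)2 and the ferrocene diphosphine Mandyphos, 1,1'-bis[bis(4-methoxy-3,5-dimethylphenyl)phosphino]-2,2'-bis[α-(dimethylamino)benzyl]ferrocene (C64H74FeN2O4P2), in the enantiomer that leads to the R product, are then used with 2-methylprop-1-en-1-yl trifluoromethanesulfonate in THF at 60 °C. The alkenylpalladium species binds the vinyl group, the benzylic carbon shifts 1,2 from boron to the α-carbon, and reductive elimination joins the terminal carbon to the alkenyl group. This gives 13 directly, where the fallback comes back to the route.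

Step 14 (demethylation). Heating with a Lewis acid could erode C2 or close the lavandulyl chain onto the neighbouring 7-OH. The fallback sets out from 29 and masks both phenols before a low-temperature cleavage. Ac2O and pyridine give the 7,4'-diacetate F3. BCl3 in CH2Cl2 at −78 → −20 °C removes only the chelated 5-O-methyl group and gives the 5-hydroxy diacetate F4; with no free phenol present, no HCl is formed during the reaction and no phenol oxygen can attack the alkenes. NH4OAc in MeOH/H2O at 25 °C then removes the two aryl acetates under near-neutral conditions. The fallback comes back to the route at 30.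

## Further compounds

F1 | step 6 | lithium ethenyl{[4-methoxy-2,6-bis(methoxymethoxy)phenyl]methyl}(pinacolato)borate | [Li+].C=C[B-]1(Cc2c(OCOC)cc(OC)cc2OCOC)OC(C)(C)C(C)(C)O1
F2 | step 13 | (2R)-7-hydroxy-2-(4-hydroxy-2-methoxyphenyl)-5-methoxy-8-[(2R)-5-methyl-2-(prop-1-en-2-yl)hex-4-en-1-yl]-2,3-dihydro-4H-chromen-4-one | C=C(C)[C@H](CC=C(C)C)Cc1c(O)cc(OC)c2c1O[C@@H](c1ccc(O)cc1OC)CC2=O
F3 | step 14 | (2S)-2-[4-(acetyloxy)-2-methoxyphenyl]-5-methoxy-8-[(2R)-5-methyl-2-(prop-1-en-2-yl)hex-4-en-1-yl]-4-oxo-3,4-dihydro-2H-chromen-7-yl acetate | C=C(C)[C@H](CC=C(C)C)Cc1c(OC(C)=O)cc(OC)c2c1O[C@H](c1ccc(OC(C)=O)cc1OC)CC2=O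
F4 | step 14 | (2S)-2-[4-(acetyloxy)-2-methoxyphenyl]-5-hydroxy-8-[(2R)-5-methyl-2-(prop-1-en-2-yl)hex-4-en-1-yl]-4-oxo-3,4-dihydro-2H-chromen-7-yl acetate | C=C(C)[C@H](CC=C(C)C)Cc1c(OC(C)=O)cc(O)c2c1O[C@H](c1ccc(OC(C)=O)cc1OC)CC2=O
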